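The numbers in the tables are calculated for substances that don't exist.

all flasks: starting material 12 mM
- green: partner 18 mM; second substrate 1.2 mM; temperature −15 °C; run made earlier
- teal: partner 18 mM; second substrate 1.8 mM; temperature 5 °C; run made earlier
- blue: partner 27 mM; second substrate 2.4 mM; temperature −15 °C; run made earlier
- Saturday's: partner 18.0 mM; second substrate 2.40 mM; temperature 20 °C; time 20 h
- Thursday's: partner 18.0 mM; second substrate 2.40 mM; temperature −10 °C; time 20 h
- Sunday's: partner 18.0 mM; second substrate 2.40 mM; temperature 5 °C; time 20 h
- Wednesday's: partner 18.0 mM; second substrate 2.40 mM; at 20 °C until 6.0 h, from then on at −10 °C; time 20 h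

| run | time / h | target / % |
|---|---|---|
| green | 25.0 | 13.2 |
| green | 50.0 | 20.1 |
| green | 72.0 | 22.1 |
| green | 96.0 | 24.2 |
| teal | 4.00 | 13.9 |
| teal | 12.0 | 14.5 |
| teal | 20.0 | 10.7 |
| teal | 30.0 | 7.3 |
| blue | 12.0 | 11.0 |
| blue | 30.0 | 21.1 |
| blue | 60.0 | 29.3 |
| blue | 96.0 | 32.8 |

(readings scatter by 0.3 percentage points)

- the best flask by amount of target, in percent of the starting material charged; "all alike" if 1.5 percentage points covers them all (Saturday's / Thursday's / Sunday's / Wednesday's / all alike)
- amount of target at the end, in percent of the starting material charged, Saturday's
- amount of target at the end, in percent of the starting material charged, Thursday's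
- amount of target at the end, in percent of the starting material charged, Sunday's
- amount of target at the end, in percent of the starting material charged, Wednesday's

At early times the target climbs in the green and blue runs, then the climb dies away with 32.8% of the starting material as target in blue, so the starting material is not what stops it. Which reagent does? Blue carries 1.50 times green's partner and its last reading is 1.36 times green's, while the rate of dying away reads 0.0315 h⁻¹ in green and 0.0344 h⁻¹ in blue. I therefore read partner as the limiting reagent, although it is charged at 1.50 equivalents, and I read a pseudo-first-order loss of partner running beside the making of target.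

So I carry blue's value, 14.6%, of the partner share: target made per unit of partner charged. Thursday's has blue's second substrate, though it stands at −10 °C against blue's −15 °C, so I estimate its plateau of target at 21.9% of the starting material.

How much of that plateau does Thursday's reach by 20 h? Teal stands near its height by 4.00 h, which I read as two rate-times, or 0.500 h⁻¹. Thursday's −10 °C lies a quarter of the way up from −15 °C to 5 °C, so on a logarithmic scale I take 0.0629 h⁻¹, and I reckon Thursday's at 15.7%.

Can a warmer flask beat that? Teal reads 10.7% at 20.0 h, less than my Thursday's figure, and Sunday's stands at teal's temperature with 2.40 mM of second substrate against teal's 1.8 mM. Saturday's and Wednesday's both start at 20 °C. For Wednesday's, the partner half-life at teal's rate, 1.39 h, is shorter than the warm stage of 6.0 h, so I reckon that a fraction 0.0498 of the partner reaches the cold stage even at that rate from a cooler flask. I pick Thursday's.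

The forecast also names Thursday's, with 1% for Saturday's, 15% for Thursday's (12.5% to 17.5%), 9% for Sunday's and 4.5% for Wednesday's. It differs from me in reading the plateaus as an equilibrium, and of Wednesday's it says “the warm period destroys most of the pool”.

The flasks give 2.63% in Saturday's, 15.5% in Thursday's, 10.5% in Sunday's and 3.98% in Wednesday's, so Thursday's leads.

    starting material + partner → target (k = 4.10 M⁻¹ h⁻¹, Ea = 68.0 kJ mol⁻¹)
    second substrate + partner → second product (k = 15.0 M⁻¹ h⁻¹, Ea = 43.0 kJ mol⁻¹)
    target ⇌ isomer of the product (K = 7.80, k = 0.0450 h⁻¹, Ea = 92.0 kJ mol⁻¹, ΔH = −17.0 kJ mol⁻¹)
    partner → decomposed reagent (k = 0.240 h⁻¹, Ea = 84.0 kJ mol⁻¹)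
    (constants at 5 °C)

At 0.384 h in Wednesday's, partner goes to decomposed reagent 7.6 times as fast as it goes to target, and its half-life by that loss is 0.45 h, shorter than the warm stage of 6.0 h. Counting target and isomer of the product together, the partner share of Wednesday's is 11.1%, and in the neighbour of Wednesday's charged with 72 mM of partner, which ends with 12.6% of target and 40.8% of isomer of the product, it is 8.90%.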